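All runs come from a simulation with constants of no real substance.

0.880 M is c(reagent) per starting volume in this flask, against 1.60 M for c(left-handed substrate) and c(right-handed substrate) together, which is less, so we take reagent as the limiting reagent.

the same everywhere: left-handed substrate 0.80 M; right-handed substrate 0.80 M
- dusk: reagent 1.1 equiv (fed, over 6.0 min); free catalyst 0.9 mol%; run made earlier; the fed solution adds 0.10 times the starting volume
- winter: reagent 1.1 equiv (fed, over 6.0 min); free catalyst 1.4 mol%; run made earlier; the fed solution adds 0.10 times the starting volume
- flask: reagent 1.10 equiv (fed, over 6.0 min); free catalyst 1.8 mol%; the fed solution adds 0.10 times the starting volume; time 6.0 h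

- dusk (time / h: left-handed substrate / %, right-handed substrate / %, left-handed product / %): 0.417: 17.1, 38.8, 35.0; 1.33: 17.1, 31.8, 42.6; 2.50: 17.8, 27.1, 43.1; 4.00: 20.5, 23.0, 43.9
- winter (time / h: left-handed substrate / %, right-handed substrate / %, left-handed product / %): 0.250: 18.2, 39.2, 33.1; 0.667: 14.6, 33.9, 40.5; 1.50: 15.7, 30.5, 41.7; 4.00: 22.2, 23.6, 43.3

(readings scatter by 1 percentage point)

- part of the left-handed substrate and right-handed substrate charged together that has reacted at 6.0 h
- excess of left-handed product over right-handed product in the product at 6.0 h
- excess of right-handed substrate over left-handed substrate among what is left of the two at 6.0 h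

- free catalyst is single-handed; left-handed substrate and right-handed substrate are mirror images of each other, charged as a racemate, each of them at the stated concentration
- charges are per starting volume, the dose included; the dosed solution carries all of it
- an excess is the difference of the two amounts in percent of their sum
- an excess is below zero if the other one leads

1. Reagent equivalents. Counted at one reagent per product, equivalents over two gives 55.0% of both substrates together; we call this share the reagent ceiling. The dusk and winter runs have the same ceiling, 55.0%, and at 4.00 h they have reacted 56.5% and 54.2%, one on each side of it.

2. Catalyst. By hand, with the reagent charge held, we expect more catalyst to bring these flasks to the ceiling sooner without raising it. The dusk run, at 0.9 mol%, has reacted 51.1% by 1.33 h; the winter run, at 1.4 mol%, has reacted 51.5% by 0.667 h. This flask carries more catalyst than either.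

3. Dosing and time. Neither appears in the ceiling. Both runs were dosed over 6.0 min, so the readings cannot test dosing. The dusk run stands at 55.1% by 2.50 h, so we expect little more conversion in this flask by 6.0 h.

4. Our reckoning. For this flask we commit to c = 55.0%. With product at the ceiling, eP is twice the left-handed product over the ceiling, minus one; the mean of the two 4.00 h readings, with their scatter, gives 58.5% as our eP for this flask. The winter run's substrate gap reads 1.4 percentage points at 4.00 h, so we expect eS near zero in this flask.

5. The forecast gives c = 55%, eP = 56%, a little below our eP, and eS = 0%, holding that “the remaining substrate racemizes”.

6. The flask gives c = 55.0%, eP = 58.4% and eS = 1.27%.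

    reagent + free catalyst + left-handed substrate → free catalyst + left-handed product (k = 0.420 /M²/s)
    reagent + free catalyst + right-handed substrate → free catalyst + right-handed product (k = 0.0650 /M²/s)
    left-handed substrate ⇌ right-handed substrate (k = 9.80 × 10⁻⁵ /s)
    2 free catalyst → spent catalyst A (k = 0.0210 /M/s)
    reagent + free catalyst → spent catalyst B (k = 6.90 × 10⁻⁵ /M/s)

7. The flask's conversion sits at the ceiling, with 0.024% of the reagent charge left at 6.00 h. The neighbour flask charged with 0.660 equiv of reagent, other charges and time held, has a ceiling of 33.0%. That neighbour flask gives c = 33.0%, with 0% of its reagent left, and its product excess is 66.1%.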